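The cyclobutane ring carries two identical (2,2'-bithiophen-5-yl)ethynyl arms on adjacent CH carbons, while its other two carbons are unsubstituted CH2 groups: the molecule is the head-to-head dimer of one conjugated enyne, 5-(but-3-en-1-ynyl)-2,2'-bithiophene, its likely biogenetic precursor. A biomimetic [2+2] photodimerisation of this monomer should join the two vinyl CH2 termini and the two alkyne-bearing CH carbons in one operation, creating the four-membered ring and both stereocentres (cis, meso). The precursor is simply the vinylacetylene monomer, reached in two steps from 5-bromo-2,2'-bithiophene and but-3-yn-1-ol by Sonogashira coupling and dehydration.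

Key step: step 3

Remark: the two stereodescriptors of the target define the cis (1R,2S) cyclobutane, an achiral meso compound, so only the relative configuration has to be controlled.

Step 1
Reactants: 1 5-bromo-2,2'-bithiophene; 2 but-3-yn-1-ol
Product: 3 4-([2,2'-bithiophen]-5-yl)but-3-yn-1-ol
Conditions: PdCl2(PPh3)2 (cat.), CuI (cat.), Et3N, THF, 60 °C, argon
Reagents that add atoms: none
Why: Sonogashira coupling, in which zerovalent palladium formed in situ inserts into the C–Br bond at C5 of the bithiophene, the copper acetylide of 2 transmetalates and reductive elimination gives the aryl alkyne, the free primary alcohol being tolerated.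

Step 2
Reactants: 3 4-([2,2'-bithiophen]-5-yl)but-3-yn-1-ol
Product: 5 5-(but-3-en-1-yn-1-yl)-2,2'-bithiophene, via homopropargylic mesylate 4 (not isolated)
Conditions: MsCl, Et3N, CH2Cl2, 0 °C; then DBU, 0 °C to rt, in the dark
Reagents that add atoms: methanesulfonyl chloride, CS(=O)(=O)Cl (its sulfonyl group is carried only by intermediate 4 and leaves again in the elimination)
Why: O-sulfonylation followed by E2 elimination, in which the propargylic C–H bonds of 4 are acidified by the aryl alkyne so that DBU should give the conjugated enyne, the standard dehydration of homopropargylic alcohols to vinylacetylenes.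

Step 3
Reactants: 5 5-(but-3-en-1-yn-1-yl)-2,2'-bithiophene (two molecules)
Product: 6 isocardopatine, cis-1,2-bis[([2,2'-bithiophen]-5-yl)ethynyl]cyclobutane (1R,2S, meso)
Conditions: hν (365 nm), rigorously degassed benzene (ca. 0.5 M), 15 °C, stopped at partial conversion; SiO2 chromatography to separate 6 from its trans isomer and unreacted 5
Reagents that add atoms: none
Why: Light absorbed by the bithienyl-enyne chromophore of 5 populates, after intersystem crossing, a triplet whose vinyl CH2 terminus adds to the vinyl CH2 terminus of a ground-state molecule, so the CH2–CH2 bond forms first and leaves a triplet 1,4-biradical with two propargylic radical centres, each delocalised into its alkynyl-bithienyl arm; spin inversion and recombination of these two centres then makes the CH–CH bond. The closest known reaction type is the stepwise triplet [2+2] photodimerisation of styrenes, 1,3-dienes and conjugated 1,3-enynes to 1,2-disubstituted cyclobutanes, and the step copies the presumed biogenesis of the skeleton from the monomer. The only ring closed is the cyclobutane, by recombination of the 1,4-biradical (formal [2+2] cycloaddition of two alkenes). Both stereocentres arise in this ring closure, the cis (meso) relationship resulting when the biradical collapses from the folded conformer in which the two bithienylethynyl arms lie stacked face to face; absolute control is not needed because the product is achiral. The step needs head-to-head regioselectivity, secured by the doubly propargylic biradical; chemoselectivity for the terminal vinyl group over the alkyne and thiophene π bonds, secured by the accessibility and spin density of the vinyl terminus; and cis selectivity, which the substrate secures only in part, since concentrated solution should favour stacked encounter pairs but the trans isomer is expected alongside and has to be removed by chromatography. Irradiation at the long-wavelength edge of the monomer band, exclusion of oxygen and interruption at partial conversion should limit photocycloreversion of the less conjugated product and photo-oxidation.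

Compound list
1 | 5-bromo-2,2'-bithiophene | Brc1ccc(-c2cccs2)s1 | starting material
2 | but-3-yn-1-ol | C#CCCO | starting material
3 | 4-([2,2'-bithiophen]-5-yl)but-3-yn-1-ol | OCCC#Cc1ccc(-c2cccs2)s1 | intermediate
4 | 4-([2,2'-bithiophen]-5-yl)but-3-yn-1-yl methanesulfonate | CS(=O)(=O)OCCC#Cc1ccc(-c2cccs2)s1 | intermediate
5 | 5-(but-3-en-1-yn-1-yl)-2,2'-bithiophene | C=CC#Cc1ccc(-c2cccs2)s1 | intermediate
6 | isocardopatine, cis-1,2-bis[([2,2'-bithiophen]-5-yl)ethynyl]cyclobutane (1R,2S, meso) | C(#C[C@@H]1CC[C@@H]1C#Cc1ccc(-c2cccs2)s1)c1ccc(-c2cccs2)s1 | target

Total step count: 3
Longest linear sequence: 3 steps (1 → 3 → 5 → 6)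

Steps most likely to fail

Step 3 (key step). What may go wrong: unselective collapse of the 1,4-biradical (cis and trans closure competing), photocycloreversion or cis-to-trans drift of the dimer under continued irradiation, and oligomerisation of the enyne. The fallback sets out from compound 1 (with commercial diallyl ether as the source of the ring) and comes back at compound 6. It enforces the cis ring with a temporary ether bridge. Diallyl ether is irradiated (254 nm, Et2O) with catalytic (CuOTf)2·C6H6 (a salt of monovalent copper), which clamps both alkenes and should give cis-3-oxabicyclo[3.2.0]heptane F1 by intramolecular [2+2] photocycloaddition. This forms the same two cyclobutane bonds (CH2–CH2 and CH–CH) in one operation, and the fusion to the five-membered ring allows only the cis arrangement. Oxidation with catalytic RuO2 and NaIO4 should give the lactone (±)-cis-3-oxabicyclo[3.2.0]heptan-2-one F2, and reduction with LiAlH4 gives cis-cyclobutane-1,2-diyldimethanol F3. Swern oxidation (iPr2NEt, −78 °C) gives cis-cyclobutane-1,2-dicarbaldehyde F4, which is used cold and crude to avoid epimerisation. Corey–Fuchs olefination with CBr4 and PPh3 gives cis-1,2-bis(2,2-dibromoethenyl)cyclobutane F5, and n-BuLi (THF, −78 °C) followed by water gives cis-1,2-diethynylcyclobutane F6, kept in solution because of its volatility. Double Sonogashira coupling of F6 with two equivalents of 1 (PdCl2(PPh3)2, CuI, Et3N, THF) then gives 6.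

Step 2. What may go wrong: substitution of the mesylate by the amine bases in place of elimination, and base- or light-induced oligomerisation of the sensitive vinylacetylene during isolation. The fallback sets out from compound 1 and comes back at compound 5. It builds the enyne by C(sp)–C(sp2) coupling and needs no elimination. Sonogashira coupling of 1 with ethynyltrimethylsilane (PdCl2(PPh3)2, CuI, Et3N, 60 °C) gives 5-[(trimethylsilyl)ethynyl]-2,2'-bithiophene F7. Methanolysis (K2CO3, MeOH/THF, rt) gives 5-ethynyl-2,2'-bithiophene F8. A second Sonogashira coupling of F8 with vinyl bromide (solution in THF; Pd(PPh3)4, CuI, Et2NH, rt) gives 5 under mild, nearly neutral conditions.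

Step 1. What may go wrong: slow oxidative addition into the electron-rich bromothiophene, so that copper-mediated oxidative homocoupling of the alkynol consumes the alkyne. The fallback sets out from compound 2 and comes back at compound 3. It reverses the order of bond construction. Commercial 2-bromo-5-iodothiophene is coupled with 2 at the iodide only (PdCl2(PPh3)2, CuI, Et3N, THF, rt) to give 4-(5-bromothiophen-2-yl)but-3-yn-1-ol F9. The thiophene–thiophene bond is then made by Stille coupling of F9 with tributyl(thiophen-2-yl)stannane (Pd(PPh3)4, toluene, 90 °C), which gives 3.

Further compounds
F1 | step 3 | cis-3-oxabicyclo[3.2.0]heptane | O1C[C@@H]2CC[C@@H]2C1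
F2 | step 3 | (±)-cis-3-oxabicyclo[3.2.0]heptan-2-one (one enantiomer drawn) | O=C1OC[C@@H]2CC[C@@H]21
F3 | step 3 | cis-cyclobutane-1,2-diyldimethanol | OC[C@@H]1CC[C@@H]1CO
F4 | step 3 | cis-cyclobutane-1,2-dicarbaldehyde | O=C[C@@H]1CC[C@@H]1C=O
F5 | step 3 | cis-1,2-bis(2,2-dibromoethenyl)cyclobutane | BrC(Br)=C[C@@H]1CC[C@@H]1C=C(Br)Br
F6 | step 3 | cis-1,2-diethynylcyclobutane | C#C[C@@H]1CC[C@@H]1C#C
F7 | step 2 | 5-[(trimethylsilyl)ethynyl]-2,2'-bithiophene | C[Si](C)(C)C#Cc1ccc(-c2cccs2)s1
F8 | step 2 | 5-ethynyl-2,2'-bithiophene | C#Cc1ccc(-c2cccs2)s1
F9 | step 1 | 4-(5-bromothiophen-2-yl)but-3-yn-1-ol | OCCC#Cc1ccc(Br)s1
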